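**Retrosynthetic overview**
- Target ⇒ one-pot hydrogenation of a penta-O-benzyl bis-chalcone (both C=C bonds saturated, all five benzyl ethers cleaved).
- Bis-chalcone ⇒ double Claisen–Schmidt condensation of a diaryl-ether dialdehyde with two equivalents of 2',4'-bis(benzyloxy)acetophenone.
- Dialdehyde ⇒ SNAr diaryl-ether formation between 4-fluoro-3-methoxybenzaldehyde and 4-(benzyloxy)-3-hydroxybenzaldehyde.
- No ring is formed: all four benzene rings are bought; only the Ar–O–Ar bond and the two three-carbon linkers are built.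

Assumption: the target has no stereocentre (it is achiral), so "single enantiomer" needs no stereocontrol; compounds 1, 2 and 4 are taken as catalogue chemicals.

**Route**

Step 1
Reactants: 1 4-fluoro-3-methoxybenzaldehyde; 2 4-(benzyloxy)-3-hydroxybenzaldehyde
Product: 3 4-(benzyloxy)-3-(4-formyl-2-methoxyphenoxy)benzaldehyde
Conditions: K2CO3 (2 equiv), DMSO, 120 °C, N2, 16 h
Reagents that add atoms: none
Why: SNAr (addition–elimination): the para-formyl group activates the C–F bond of 1 toward the phenoxide of 2, carbonate leaves both aldehydes and the benzyl ether untouched, and no stereocentre is formed.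

Step 2
Reactants: 3 4-(benzyloxy)-3-(4-formyl-2-methoxyphenoxy)benzaldehyde; 4 1-[2,4-bis(benzyloxy)phenyl]ethan-1-one (2.2 equiv)
Product: 7 (E,E)-penta-O-benzyl bis-chalcone, via ring-A mono-chalcone 5 (not isolated), via ring-B mono-chalcone 6 (not isolated)
Conditions: 50% aq KOH, EtOH/THF 1:1, rt, 24–48 h
Reagents that add atoms: none
Why: Double Claisen–Schmidt (crossed aldol) condensation: 3 has no α-hydrogen, the enolate of methyl ketone 4 adds to each aldehyde and E1cB dehydration gives the E-enones, while benzyl protection keeps 4 from being deactivated as a phenoxide; only alkene geometry is created and it is erased in step 3.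

Step 3
Reactants: 7 (E,E)-penta-O-benzyl bis-chalcone
Product: 9 verbenachalcone, via penta-O-benzylverbenachalcone 8 (not isolated)
Conditions: H2 (1 atm), 10% Pd/C, THF/MeOH 1:1, rt; stop when debenzylation is complete (LC-MS)
Reagents that add atoms: none
Why: Heterogeneous catalytic hydrogenation: Pd/C saturates the two enone C=C bonds and then hydrogenolyses the five O-benzyl ethers, while the diaryl ether, the methyl ether and the electron-rich 2,4-dioxygenated aryl ketones survive at 1 atm and rt; the product is achiral.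

**Compound list**
1 | 4-fluoro-3-methoxybenzaldehyde | COc1cc(C=O)ccc1F | starting material
2 | 4-(benzyloxy)-3-hydroxybenzaldehyde | O=Cc1ccc(OCc2ccccc2)c(O)c1 | starting material
3 | 4-(benzyloxy)-3-(4-formyl-2-methoxyphenoxy)benzaldehyde | COc1cc(C=O)ccc1Oc1cc(C=O)ccc1OCc1ccccc1 | intermediate
4 | 1-[2,4-bis(benzyloxy)phenyl]ethan-1-one (2',4'-bis(benzyloxy)acetophenone) | CC(=O)c1ccc(OCc2ccccc2)cc1OCc1ccccc1 | starting material
5 | ring-A mono-chalcone: 4-(benzyloxy)-3-{4-[(1E)-3-(2,4-bis(benzyloxy)phenyl)-3-oxoprop-1-en-1-yl]-2-methoxyphenoxy}benzaldehyde | COc1cc(/C=C/C(=O)c2ccc(OCc3ccccc3)cc2OCc2ccccc2)ccc1Oc1cc(C=O)ccc1OCc1ccccc1 | intermediate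
6 | ring-B mono-chalcone: 4-{2-(benzyloxy)-5-[(1E)-3-(2,4-bis(benzyloxy)phenyl)-3-oxoprop-1-en-1-yl]phenoxy}-3-methoxybenzaldehyde | COc1cc(C=O)ccc1Oc1cc(/C=C/C(=O)c2ccc(OCc3ccccc3)cc2OCc2ccccc2)ccc1OCc1ccccc1 | intermediate
7 | (E,E)-penta-O-benzyl bis-chalcone: (2E)-3-{4-(benzyloxy)-3-[4-((1E)-3-(2,4-bis(benzyloxy)phenyl)-3-oxoprop-1-en-1-yl)-2-methoxyphenoxy]phenyl}-1-[2,4-bis(benzyloxy)phenyl]prop-2-en-1-one | COc1cc(/C=C/C(=O)c2ccc(OCc3ccccc3)cc2OCc2ccccc2)ccc1Oc1cc(/C=C/C(=O)c2ccc(OCc3ccccc3)cc2OCc2ccccc2)ccc1OCc1ccccc1 | intermediate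
8 | penta-O-benzylverbenachalcone: 3-{4-(benzyloxy)-3-[4-(3-(2,4-bis(benzyloxy)phenyl)-3-oxopropyl)-2-methoxyphenoxy]phenyl}-1-[2,4-bis(benzyloxy)phenyl]propan-1-one | COc1cc(CCC(=O)c2ccc(OCc3ccccc3)cc2OCc2ccccc2)ccc1Oc1cc(CCC(=O)c2ccc(OCc3ccccc3)cc2OCc2ccccc2)ccc1OCc1ccccc1 | intermediate
9 | verbenachalcone: 1-(2,4-dihydroxyphenyl)-3-{3-[4-(3-(2,4-dihydroxyphenyl)-3-oxopropyl)-2-methoxyphenoxy]-4-hydroxyphenyl}propan-1-one | COc1cc(CCC(=O)c2ccc(O)cc2O)ccc1Oc1cc(CCC(=O)c2ccc(O)cc2O)ccc1O | target

**Total step count:** 3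
**Longest linear sequence:** 3 steps (1 → 3 → 7 → 9)

**Steps most likely to fail, with fallbacks**

Step 1 (SNAr). The ortho-methoxy group deactivates and shields the C–F carbon of 1, and the phenol of 2 is itself ortho-substituted, so conversion may stall or the aldehydes may degrade at 120 °C. The fallback sets out from 2 and comes back to the route at 3. It replaces addition–elimination by a copper-catalysed Ullmann-type C–O coupling of 2 with commercial 4-bromo-3-methoxybenzaldehyde (CuI, picolinic acid, K3PO4, DMSO, 90 °C). This does not depend on carbonyl activation of the halide and tolerates aldehydes. It makes no compound outside the list (entry F0).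

Step 3 (global hydrogenation). The risk is over-reduction of the aryl ketones to benzylic alcohols or methylenes before the last benzyl ether is gone, or incomplete debenzylation of the poorly soluble substrate. The fallback sets out from 7 and comes back at 9, separating the two events and making the deprotection non-reductive. Alkene-selective hydrogenation (H2, Pd/C poisoned with Ph2S, EtOAc/THF, rt) stops at penta-O-benzylverbenachalcone 8, which is now isolated. Lewis-acid debenzylation (BCl3, pentamethylbenzene as cation scavenger, CH2Cl2, −78 °C, then MeOH/water) then gives 9 with the methyl ether and ketones intact. No compound outside the list is made (entry F0).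

Step 2 (double Claisen–Schmidt). The mono-chalcones 5 and 6 may precipitate before the second condensation, or hydroxide may cause Cannizzaro or Michael side reactions. The fallback sets out from 4 and comes back at 7, replacing the aldol condensation by a double Wittig olefination with a stabilised ylide. α-Bromination of 4 (CuBr2, EtOAc/CHCl3, reflux) gives 2-bromo-1-[2,4-bis(benzyloxy)phenyl]ethan-1-one F1. PPh3 in toluene at rt converts it into {2-[2,4-bis(benzyloxy)phenyl]-2-oxoethyl}triphenylphosphonium bromide F2. Aqueous NaOH/CH2Cl2 deprotonates this to the stabilised ylide 1-[2,4-bis(benzyloxy)phenyl]-2-(triphenyl-λ5-phosphanylidene)ethan-1-one F3. Heating F3 (2.3 equiv) with dialdehyde 3 in toluene at reflux gives the E,E-bis-enone 7 under neutral conditions.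

**Further compounds**
F0 | step 1 | none | none
F1 | step 2 | 2-bromo-1-[2,4-bis(benzyloxy)phenyl]ethan-1-one | O=C(CBr)c1ccc(OCc2ccccc2)cc1OCc1ccccc1
F2 | step 2 | {2-[2,4-bis(benzyloxy)phenyl]-2-oxoethyl}triphenylphosphonium bromide | [Br-].O=C(C[P+](c1ccccc1)(c1ccccc1)c1ccccc1)c1ccc(OCc2ccccc2)cc1OCc1ccccc1
F3 | step 2 | 1-[2,4-bis(benzyloxy)phenyl]-2-(triphenyl-λ5-phosphanylidene)ethan-1-one | O=C(C=P(c1ccccc1)(c1ccccc1)c1ccccc1)c1ccc(OCc2ccccc2)cc1OCc1ccccc1
F0 | step 3 | none | none
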